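**Strategy.** The chalcone is cut at the bond between the ketone carbon and the alpha carbon of the enone. The free hydroxyl on ring A (C5–OH of the chromene, ortho to the acyl-bearing C6) serves as a chelating handle: rhodium-catalysed hydroacylation adds the formyl C–H bond of 5-hydroxy-2,2-dimethyl-2H-chromene-6-carbaldehyde across the terminal alkyne of 4-ethynyl-2-prenylphenol. In one protecting-group-free, fully atom-economical operation this joins the chromene half and the prenylated ring B half, creates the ketone and sets the E-alkene by syn addition. The precursors are thus a salicylaldehyde and an aryl acetylene, neither of which contains the enone.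

Key step: step 4

Remark: the target has no stereocentre, and its only stereochemical element, the E enone, is set in step 4. The phenol of the alkyne partner is assumed to need no protection there, because only the ortho-formyl phenoxide of the aldehyde partner can chelate rhodium.

**Step 1**
Reactants: 1 2,4-dihydroxybenzaldehyde; 2 3-methylbut-2-enal
Product: 4 5-hydroxy-2,2-dimethyl-2H-chromene-6-carbaldehyde, via ortho-quinone methide 3 (not isolated)
Conditions: pyridine, 120 °C, sealed tube
Reagents that add atoms: none
Why: Aldol-type condensation of ring carbon C3 (flanked by both hydroxyls) with the enal and loss of water should give ortho-quinone methide 3, whose oxa-6π electrocyclisation onto the non-chelated C4 oxygen closes the 2H-pyran (chromenylation of a resorcinol), while the C2 hydroxyl stays hydrogen-bonded to the formyl group and so fixes the angular regiochemistry.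

**Step 2**
Reactants: 5 4-hydroxybenzaldehyde; 6 1-bromo-3-methylbut-2-ene
Product: 7 4-hydroxy-3-(3-methylbut-2-en-1-yl)benzaldehyde
Conditions: 10% aq. KOH, rt
Reagents that add atoms: none
Why: Ortho C-alkylation of an ambident phenoxide in water (SN2 at the primary allylic bromide), where hydrogen bonding to the phenoxide oxygen disfavours O-alkylation and the blocked para position leaves only the ortho carbon, the neutral O-prenyl ether being removable by base extraction.

**Step 3**
Reactants: 7 4-hydroxy-3-(3-methylbut-2-en-1-yl)benzaldehyde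
Product: 9 4-ethynyl-2-(3-methylbut-2-en-1-yl)phenol, via diazoalkene 8 (not isolated)
Conditions: Ohira–Bestmann reagent, K2CO3, MeOH, 0 °C to rt
Reagents that add atoms: Ohira–Bestmann reagent, dimethyl (1-diazo-2-oxopropyl)phosphonate, CC(=O)C(=[N+]=[N-])P(=O)(OC)OC
Why: Seyferth–Gilbert homologation in its Ohira–Bestmann form, in which methanolysis of the reagent gives the dimethyl (diazomethyl)phosphonate anion, which adds to the aldehyde and eliminates in Horner–Wadsworth–Emmons fashion to diazoalkene 8, whose loss of N2 and 1,2-hydrogen shift should give the terminal alkyne while the prenyl alkene stays untouched.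

**Step 4**
Reactants: 4 5-hydroxy-2,2-dimethyl-2H-chromene-6-carbaldehyde; 9 4-ethynyl-2-(3-methylbut-2-en-1-yl)phenol
Product: 10 paratocarpin B, (E)-1-(5-hydroxy-2,2-dimethyl-2H-chromen-6-yl)-3-[4-hydroxy-3-(3-methylbut-2-en-1-yl)phenyl]prop-2-en-1-one
Conditions: [RhCl(cod)]2 (2.5 mol %), dppf (1,1'-bis(diphenylphosphino)ferrocene, 5 mol %), Na2CO3 (10 mol %), toluene, 90 °C, argon, slow addition of 9
Reagents that add atoms: none
Why: Chelation-assisted rhodium-catalysed intermolecular alkyne hydroacylation: the phenoxide of 4 binds monovalent rhodium and oxidative addition of the formyl C–H bond gives a five-membered O,C-chelated acyl hydride of trivalent rhodium, in which chelation suppresses decarbonylation. Syn hydrometalation of the terminal alkyne of 9 places rhodium on the unsubstituted carbon, and C–C reductive elimination then forms the bond between the acyl carbon and the former terminal alkyne carbon. The closest known reaction type is the coupling of salicylaldehydes with terminal alkynes to 2-hydroxyaryl vinyl ketones under [RhCl(cod)]2/dppf/Na2CO3. No ring is closed and no stereocentre is formed; the E geometry follows from the syn addition of acyl and hydrogen across the triple bond. The step needs linear over branched regioselectivity, which the steric demand of the aryl group toward the dppf-ligated chelate should secure, and chemoselectivity for the alkyne over the prenyl and chromene alkenes, which are trisubstituted and cis-disubstituted and should not insert. Only catalytic weak base in toluene is present, so the 2'-hydroxychalcone should not close to the flavanone.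

**Compound list**
1 | 2,4-dihydroxybenzaldehyde | O=Cc1ccc(O)cc1O | starting material
2 | 3-methylbut-2-enal | CC(C)=CC=O | starting material
3 | (Z)-2-hydroxy-3-(3-methylbut-2-en-1-ylidene)-4-oxocyclohexa-1,5-diene-1-carbaldehyde (ortho-quinone methide, formed in the flask, not isolated) | O=CC1=C(O)/C(=C/C=C(C)C)C(=O)C=C1 | intermediate
4 | 5-hydroxy-2,2-dimethyl-2H-chromene-6-carbaldehyde | O=Cc1ccc2c(c1O)C=CC(C)(C)O2 | intermediate
5 | 4-hydroxybenzaldehyde | O=Cc1ccc(O)cc1 | starting material
6 | 1-bromo-3-methylbut-2-ene | CC(C)=CCBr | starting material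
7 | 4-hydroxy-3-(3-methylbut-2-en-1-yl)benzaldehyde | CC(C)=CCc1cc(C=O)ccc1O | intermediate
8 | 4-(2-diazoethenyl)-2-(3-methylbut-2-en-1-yl)phenol (diazoalkene, formed in the flask, not isolated) | CC(C)=CCc1cc(C=C=[N+]=[N-])ccc1O | intermediate
9 | 4-ethynyl-2-(3-methylbut-2-en-1-yl)phenol | CC(C)=CCc1cc(C#C)ccc1O | intermediate
10 | paratocarpin B, (E)-1-(5-hydroxy-2,2-dimethyl-2H-chromen-6-yl)-3-[4-hydroxy-3-(3-methylbut-2-en-1-yl)phenyl]prop-2-en-1-one | CC(C)=CCc1cc(/C=C/C(=O)c2ccc3c(c2O)C=CC(C)(C)O3)ccc1O | target

**Total step count:** 4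
**Longest linear sequence:** 3 steps (5 → 7 → 9 → 10)

**Steps most likely to fail**

Step 4. The alkyne may insert into the acyl rhodium hydride with the opposite orientation, delivering the acyl group to the aryl-bearing carbon, and the electron-rich aryl acetylene may oligomerise on rhodium before it is hydroacylated. The fallback makes the same bond by stoichiometric alkenylmetal addition to the aldehyde and reaches the ketone by oxidation; it sets out from 9 (with 4 as partner) and comes back at 10.
- Silylation of 9 (t-BuMe2SiCl, imidazole, DMF) should give tert-butyl[4-ethynyl-2-(3-methylbut-2-en-1-yl)phenoxy]dimethylsilane F1.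
- Syn hydrozirconation with Cp2Zr(H)Cl in CH2Cl2 should give the (E)-alkenylzirconocene chloride F2.
- Transmetalation with Me2Zn at −65 °C should give the (E)-alkenyl(methyl)zinc F3.
- Addition of F3 at 0 °C to 4, whose phenol is first masked as the methylzinc phenoxide with one equivalent of Me2Zn, should give after NH4Cl work-up the racemic allylic alcohol (E)-3-[4-(tert-butyldimethylsilyloxy)-3-(3-methylbut-2-en-1-yl)phenyl]-1-(5-hydroxy-2,2-dimethyl-2H-chromen-6-yl)prop-2-en-1-ol F4.
- MnO2 in CH2Cl2 should oxidise the allylic, benzylic alcohol to the silyl-protected chalcone (E)-3-[4-(tert-butyldimethylsilyloxy)-3-(3-methylbut-2-en-1-yl)phenyl]-1-(5-hydroxy-2,2-dimethyl-2H-chromen-6-yl)prop-2-en-1-one F5.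
- Bu4NF buffered with AcOH in THF at 0 °C should remove the silyl group and give 10.

Step 3. The phenol is deprotonated under the basic methanolic conditions, which lowers the electrophilicity of the aldehyde, so that addition of the diazophosphonate anion may stall while the reagent decomposes. The fallback masks the phenol and homologates under aprotic conditions by the Colvin rearrangement; it sets out from 7 and comes back at 9.
- Silylation of 7 (i-Pr3SiCl, imidazole, DMF) should give 3-(3-methylbut-2-en-1-yl)-4-(triisopropylsilyloxy)benzaldehyde F6.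
- Lithiated trimethylsilyldiazomethane (Me3SiCHN2, LiN(i-Pr)2, THF, −78 °C to rt) should add to the aldehyde and eliminate in Peterson fashion to the diazoalkene [4-(2-diazoethenyl)-2-(3-methylbut-2-en-1-yl)phenoxy]triisopropylsilane F7.
- F7 should lose N2 and rearrange to [4-ethynyl-2-(3-methylbut-2-en-1-yl)phenoxy]triisopropylsilane F8.
- Bu4NF in THF at 0 °C should then give 9.

Step 2. O-alkylation and double alkylation of the ambident phenoxide may outrun mono-C-alkylation, so that conversion to the ortho-prenyl phenol stays low. The fallback makes the ortho carbon–carbon bond by aromatic Claisen rearrangement and the prenyl terminus by cross-metathesis; it sets out from 5 and comes back at 7.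
- O-Allylation of 5 (allyl bromide, K2CO3, acetone, reflux) should give 4-(allyloxy)benzaldehyde F9.
- Heating in N,N-diethylaniline at 200 °C should bring about the [3,3]-sigmatropic shift to the racemic dienone 4-oxo-3-(prop-2-en-1-yl)cyclohexa-1,5-diene-1-carbaldehyde F10.
- F10 should tautomerise in the flask to 3-allyl-4-hydroxybenzaldehyde F11.
- Cross-metathesis with excess 2-methylbut-2-ene (second-generation Grubbs catalyst, RuCl2(=CHPh)(PCy3)(H2IMes), CH2Cl2, 40 °C) should exchange the terminal methylene for an isopropylidene group and give 7.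

**Further compounds**
F1 | step 4 | tert-butyl[4-ethynyl-2-(3-methylbut-2-en-1-yl)phenoxy]dimethylsilane | CC(C)=CCc1cc(C#C)ccc1O[Si](C)(C)C(C)(C)C
F2 | step 4 | chlorobis(cyclopentadienyl)[(E)-2-{4-(tert-butyldimethylsilyloxy)-3-(3-methylbut-2-en-1-yl)phenyl}ethenyl]zirconium | CC(C)=CCc1cc(/C=C/[Zr](Cl)(C2C=CC=C2)C2C=CC=C2)ccc1O[Si](C)(C)C(C)(C)C
F3 | step 4 | [(E)-2-{4-(tert-butyldimethylsilyloxy)-3-(3-methylbut-2-en-1-yl)phenyl}ethenyl](methyl)zinc | CC(C)=CCc1cc(/C=C/[Zn]C)ccc1O[Si](C)(C)C(C)(C)C
F4 | step 4 | (E)-3-[4-(tert-butyldimethylsilyloxy)-3-(3-methylbut-2-en-1-yl)phenyl]-1-(5-hydroxy-2,2-dimethyl-2H-chromen-6-yl)prop-2-en-1-ol (racemic) | CC(C)=CCc1cc(/C=C/C(O)c2ccc3c(c2O)C=CC(C)(C)O3)ccc1O[Si](C)(C)C(C)(C)C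
F5 | step 4 | (E)-3-[4-(tert-butyldimethylsilyloxy)-3-(3-methylbut-2-en-1-yl)phenyl]-1-(5-hydroxy-2,2-dimethyl-2H-chromen-6-yl)prop-2-en-1-one | CC(C)=CCc1cc(/C=C/C(=O)c2ccc3c(c2O)C=CC(C)(C)O3)ccc1O[Si](C)(C)C(C)(C)C
F6 | step 3 | 3-(3-methylbut-2-en-1-yl)-4-(triisopropylsilyloxy)benzaldehyde | CC(C)=CCc1cc(C=O)ccc1O[Si](C(C)C)(C(C)C)C(C)C
F7 | step 3 | [4-(2-diazoethenyl)-2-(3-methylbut-2-en-1-yl)phenoxy]triisopropylsilane | CC(C)=CCc1cc(C=C=[N+]=[N-])ccc1O[Si](C(C)C)(C(C)C)C(C)C
F8 | step 3 | [4-ethynyl-2-(3-methylbut-2-en-1-yl)phenoxy]triisopropylsilane | CC(C)=CCc1cc(C#C)ccc1O[Si](C(C)C)(C(C)C)C(C)C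
F9 | step 2 | 4-(allyloxy)benzaldehyde | C=CCOc1ccc(C=O)cc1
F10 | step 2 | 4-oxo-3-(prop-2-en-1-yl)cyclohexa-1,5-diene-1-carbaldehyde (racemic) | O=CC1=CC(CC=C)C(=O)C=C1
F11 | step 2 | 3-allyl-4-hydroxybenzaldehyde | C=CCc1cc(C=O)ccc1O
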